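The trap in these flasks is to read target as something that piles up with time: in the alder run it sinks from 27% to 19% while starting material is still falling.

| setting | alder | ash | Saturday's | Tuesday's | Wednesday's |
|---|---|---|---|---|---|
| starting material | 0.24 M | 0.24 M | 0.24 M | 0.24 M | 0.24 M |
| reagent | 0.288 M | 0.288 M | 0.288 M | 0.288 M | 0.288 M |
| second substrate | 0.024 M | 0.096 M | 0.0480 M | 0.0480 M | 0.0480 M |
| temperature | 114 °C | 122 °C | 110 °C | 125 °C |  |
| remark | run made earlier | run made earlier |  |  | at 125 °C until 2.0 min, from then on at 110 °C |
| time |  |  | 3.0 min | 3.0 min | 3.0 min |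

| run | time / s | target / % | starting material / % |
|---|---|---|---|
| alder | 20.0 | 27 | 58 |
| alder | 40.0 | 27 | 47 |
| alder | 60.0 | 24 | 43 |
| alder | 80.0 | 18 | 37 |
| alder | 120 | 19 | 29 |
| ash | 10.0 | 17 | 60 |
| ash | 15.0 | 17 | 56 |
| ash | 30.0 | 11 | 44 |
| ash | 40.0 | 12 | 37 |
| ash | 60.0 | 7 | 30 |

(scatter of a reading: 1.5 percentage points)

1. which flask leads in amount of target, in percent of the starting material charged ("all alike" within 1.5 percentage points) (Saturday's / Tuesday's / Wednesday's / all alike)
2. how much target is there at the end, in percent of the starting material charged: Saturday's
3. how much target is there at the end, in percent of the starting material charged: Tuesday's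
4. how much target is there at the end, in percent of the starting material charged: Wednesday's

- the earlier runs were read with a standard deviation of 1.5 percentage points

Divide one reading by the other and time drops out. If target forms and reverts at equal rates and c(reagent) moves little, c(target)/c(starting material) stands still, and the readings from 60.0 s in alder and 30.0 s in ash give pooled quotients of

alder: 0.560; ash: 0.270

Target needs reagent, so divide again. I assume each second substrate takes one reagent and subtract that, plus the target of the last reading, from the reagent charge:

alder: K = 2.56 M⁻¹; ash: K = 1.54 M⁻¹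

This K, c(target)/(c(starting material)·c(reagent)), is the balance constant, an apparent equilibrium constant. These are readings with scatter, and the runs differ in second substrate as well as temperature. I take alder's for the cold flask and ash's for the hot one, which gives the share of the pool (target plus starting material) that is target:

Saturday's: 33.3%; Tuesday's: 25.6%

The weak link is the pool, which I extend past the last readings at each run's own first-order loss:

Saturday's: 34.1%; Tuesday's: 6.37%

So I commit to 11.3% target for Saturday's, 1.63% for Tuesday's and, giving Wednesday's the hot pool with the cold share, 2.12%. Saturday's leads in this reckoning. The pool cancels in Wednesday's over Tuesday's, which leaves 1.30.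

The forecast, reasoning from “a fast reversible interconversion, with the target favoured by cooling”, named Saturday's with 16%, 2.5% and 5%, each above mine.

The flasks give 16.6%, 6.89% and 9.25%, so Saturday's leads, and Wednesday's over Tuesday's is 1.34.

    starting material + reagent ⇌ target (K = 2.70 M⁻¹, k = 0.140 M⁻¹ s⁻¹, Ea = 80.0 kJ mol⁻¹, ΔH = −36.0 kJ mol⁻¹)
    second substrate + reagent → second product (k = 3.60 M⁻¹ s⁻¹, Ea = 53.0 kJ mol⁻¹)
    starting material + second substrate → cross product (k = 0.280 M⁻¹ s⁻¹, Ea = 59.0 kJ mol⁻¹)
    starting material ⇌ dormant form (K = 5.40, k = 0.00780 s⁻¹, Ea = 119 kJ mol⁻¹, ΔH = −17.0 kJ mol⁻¹)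
    (constants at 110 °C)

Tuesday's slowest mode has a half-life of 0.392 min at the end, far shorter than its 3.0 min, and ten times as long leaves 6.79% target. At the end Tuesday's pool stands at 24.1%, not my 6.37%, with 74.5% as dormant form, and target is 28.6% of that pool where my share was 25.6%. For Tuesday's recipe with 1.2 M reagent, 1.54 M⁻¹ times reagent less second substrate gives a quotient of 1.78. The computed flask holds 27.6% target over 14.3% starting material, a quotient of 1.93.

The runs stem from a simulated flask from invented constants, noise included.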